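**Retrosynthetic overview**
1. The target comes from its penta-benzyl derivative (four aryl benzyl ethers, one benzyl ester) by one neutral hydrogenolysis at the end.
2. The pyranone ring is the only ring built and is closed last, by acid cyclodehydration of an o-hydroxyaryl 1,3-diketone that comes from oxidation of a β-hydroxy ketone.
3. Key C–C bond (ketone α-carbon to carbinol carbon, later C3–C2 of the chromone): intermolecular aldol addition of the lithium enolate of a 2-hydroxy-6-heptylacetophenone to a (2-benzyloxycarbonylaryl)acetaldehyde.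
4. The acetophenone comes from 5-heptylresorcinol (Hoesch acylation, 4-O-benzylation), made from 3,5-dimethoxybenzaldehyde and a C6 Wittig salt.
5. The arylacetaldehyde comes from a 2-allylbenzoate (alkene cleavage), made by aromatic Claisen rearrangement of a 5-allyloxybenzoate derived from 5-bromo-2,4-dihydroxybenzoic acid.

Assumption: the target has no stereocentre and no stereogenic double bond, so it is a single achiral compound and no enantiocontrol is needed.

**Route**

Step 1
Reactants: 1 hexyltriphenylphosphonium bromide; 2 3,5-dimethoxybenzaldehyde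
Product: 4 1-[(Z)-hept-1-en-1-yl]-3,5-dimethoxybenzene (Z/E mixture), via hexylidenetriphenylphosphorane 3 (not isolated)
Conditions: 1 (1.2 equiv), KOtBu (1.2 equiv), THF, 0 °C, 30 min; then 2, 0 °C → rt
Reagents that add atoms: none
Why: Wittig olefination of a non-enolisable aryl aldehyde with a non-stabilised ylide is dependable, and the Z/E ratio does not matter because the alkene is hydrogenated next.

Step 2
Reactants: 4 1-[(Z)-hept-1-en-1-yl]-3,5-dimethoxybenzene (Z/E mixture)
Product: 5 1-heptyl-3,5-dimethoxybenzene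
Conditions: H2 (1 atm), 10% Pd/C, EtOAc, rt
Reagents that add atoms: none
Why: Catalytic hydrogenation of a disubstituted styrene-type alkene is clean and aryl methyl ethers are inert to it.

Step 3
Reactants: 5 1-heptyl-3,5-dimethoxybenzene
Product: 6 5-heptylbenzene-1,3-diol
Conditions: BBr3 (3 equiv), CH2Cl2, −78 °C → rt; then H2O
Reagents that add atoms: none
Why: Lewis-acid ether cleavage with BBr3 removes both methyl groups and nothing else in the molecule can react.

Step 4
Reactants: 6 5-heptylbenzene-1,3-diol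
Product: 8 1-(2-heptyl-4,6-dihydroxyphenyl)ethan-1-one, via ketiminium chloride 7 (not isolated)
Conditions: MeCN (1.5 equiv), ZnCl2, HCl (g), Et2O, 0 °C, 24 h; decant; then H2O, reflux, 2 h
Reagents that add atoms: acetonitrile CC#N; water O
Why: Houben–Hoesch acylation of a 5-alkylresorcinol goes para to one OH and ortho to the other (as in orcinol → orcacetophenone), and the deactivating iminium group stops the reaction after one acylation.

Step 5
Reactants: 8 1-(2-heptyl-4,6-dihydroxyphenyl)ethan-1-one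
Product: 9 1-[4-(benzyloxy)-2-heptyl-6-hydroxyphenyl]ethan-1-one
Conditions: BnBr (1.05 equiv), K2CO3 (1.5 equiv), acetone, reflux
Reagents that add atoms: benzyl bromide BrCc1ccccc1
Why: Williamson etherification is selective for the 4-OH because the OH ortho to the acetyl group is tied up in an intramolecular hydrogen bond.

Step 6
Reactants: 10 5-bromo-2,4-dihydroxybenzoic acid
Product: 11 benzyl 2,4-bis(benzyloxy)-5-bromobenzoate
Conditions: BnBr (3.6 equiv), K2CO3 (4.5 equiv), DMF, 70 °C
Reagents that add atoms: benzyl bromide BrCc1ccccc1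
Why: Exhaustive Williamson O-alkylation with excess BnBr in DMF benzylates the carboxylate and both phenols, including the chelated 2-OH.

Step 7
Reactants: 11 benzyl 2,4-bis(benzyloxy)-5-bromobenzoate
Product: 12 benzyl 2,4-bis(benzyloxy)-5-(4,4,5,5-tetramethyl-1,3,2-dioxaborolan-2-yl)benzoate
Conditions: B2pin2 (1.3 equiv), Pd(dppf)Cl2·CH2Cl2 (5 mol %), KOAc (3 equiv), 1,4-dioxane, 90 °C
Reagents that add atoms: bis(pinacolato)diboron CC1(C)OB(OC1(C)C)B1OC(C)(C)C(C)(C)O1
Why: Miyaura borylation works on electron-rich ortho-alkoxy aryl bromides and the weak acetate base leaves the benzyl ester alone.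

Step 8
Reactants: 12 benzyl 2,4-bis(benzyloxy)-5-(4,4,5,5-tetramethyl-1,3,2-dioxaborolan-2-yl)benzoate
Product: 13 benzyl 2,4-bis(benzyloxy)-5-hydroxybenzoate
Conditions: NaBO3·4H2O (3 equiv), THF/H2O 1:1, rt
Reagents that add atoms: sodium perborate [Na+].[Na+].O[B-]1(O)OO[B-](O)(O)OO1
Why: Oxidation of the aryl boronate (1,2-aryl shift from boron to peroxide oxygen) with mild perborate gives the phenol without hydrolysing the benzyl ester.

Step 9
Reactants: 13 benzyl 2,4-bis(benzyloxy)-5-hydroxybenzoate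
Product: 14 benzyl 5-(allyloxy)-2,4-bis(benzyloxy)benzoate
Conditions: allyl bromide (1.5 equiv), K2CO3 (2 equiv), acetone, reflux
Reagents that add atoms: allyl bromide C=CCBr
Why: Williamson O-allylation of the only free phenol is unambiguous.

Step 10
Reactants: 14 benzyl 5-(allyloxy)-2,4-bis(benzyloxy)benzoate
Product: 15 benzyl 2-allyl-4,6-bis(benzyloxy)-3-hydroxybenzoate
Conditions: N,N-diethylaniline, 190 °C, Ar, 8 h
Reagents that add atoms: none
Why: In this aromatic Claisen rearrangement ([3,3]-sigmatropic shift, then rearomatisation) one ortho position carries OBn, so the allyl group can only end up on the free carbon between the oxygen and the ester.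

Step 11
Reactants: 15 benzyl 2-allyl-4,6-bis(benzyloxy)-3-hydroxybenzoate
Product: 16 benzyl 2-allyl-3,4,6-tris(benzyloxy)benzoate
Conditions: BnBr (1.5 equiv), K2CO3 (2 equiv), TBAI (cat.), DMF, 60 °C
Reagents that add atoms: benzyl bromide BrCc1ccccc1
Why: Williamson benzylation in DMF is forcing enough for the flanked phenol and caps the OH that could otherwise cyclise onto the side-chain carbonyl later.

Step 12
Reactants: 16 benzyl 2-allyl-3,4,6-tris(benzyloxy)benzoate
Product: 18 benzyl 3,4,6-tris(benzyloxy)-2-(2-oxoethyl)benzoate, via racemic 1,2-diol 17 (not isolated)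
Conditions: OsO4 (2 mol %), NaIO4 (4 equiv), 2,6-lutidine (2 equiv), dioxane/H2O 3:1, rt; crude aldehyde used at once
Reagents that add atoms: osmium tetroxide O=[Os](=O)(=O)=O; sodium periodate [Na+].[O-]I(=O)(=O)=O
Why: Lemieux–Johnson oxidation (dihydroxylation, then periodate glycol cleavage) attacks only the terminal alkene, and the transient diol stereocentre is racemic and destroyed in the same flask.

Step 13
Reactants: 9 1-[4-(benzyloxy)-2-heptyl-6-hydroxyphenyl]ethan-1-one; 18 benzyl 3,4,6-tris(benzyloxy)-2-(2-oxoethyl)benzoate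
Product: 20 benzyl 3,4,6-tris(benzyloxy)-2-{4-[4-(benzyloxy)-2-heptyl-6-hydroxyphenyl]-2-hydroxy-4-oxobutyl}benzoate (racemic), via dilithium phenoxide-enolate 19 (not isolated)
Conditions: 9 (1.3 equiv), LiHMDS (2.8 equiv), THF, −78 → −20 °C, 1 h; then 18 (1.0 equiv), −78 °C, 30 min; AcOH quench at −78 °C
Reagents that add atoms: none
Why: In this intermolecular aldol addition the kinetic methyl-ketone enolate adds to the unhindered aldehyde at −78 °C faster than it deprotonates it, the 2,6-disubstituted benzyl benzoate is too hindered to react, and the new carbinol stereocentre is formed racemic and is removed by oxidation in step 14.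

Step 14
Reactants: 20 benzyl 3,4,6-tris(benzyloxy)-2-{4-[4-(benzyloxy)-2-heptyl-6-hydroxyphenyl]-2-hydroxy-4-oxobutyl}benzoate (racemic)
Product: 21 benzyl 3,4,6-tris(benzyloxy)-2-{4-[4-(benzyloxy)-2-heptyl-6-hydroxyphenyl]-2,4-dioxobutyl}benzoate
Conditions: Dess–Martin periodinane (1.3 equiv), CH2Cl2, 0 °C → rt, 1 h
Reagents that add atoms: none
Why: Dess–Martin oxidation turns the β-hydroxy ketone into the 1,3-diketone under neutral conditions, so the diketone never meets base that could drive a Dieckmann closure onto the ortho ester.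

Step 15
Reactants: 21 benzyl 3,4,6-tris(benzyloxy)-2-{4-[4-(benzyloxy)-2-heptyl-6-hydroxyphenyl]-2,4-dioxobutyl}benzoate
Product: 22 benzyl 3,4,6-tris(benzyloxy)-2-{[7-(benzyloxy)-5-heptyl-4-oxo-4H-chromen-2-yl]methyl}benzoate
Conditions: conc. HCl (cat.), MeOH/THF 1:1, 50 °C, 2 h
Reagents that add atoms: none
Why: In this acid-catalysed cyclodehydration the free phenol adds to the distal ketone and loses water to give the aromatic γ-pyrone, while the benzyl ethers and the hindered benzyl ester survive dilute acid.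

Step 16
Reactants: 22 benzyl 3,4,6-tris(benzyloxy)-2-{[7-(benzyloxy)-5-heptyl-4-oxo-4H-chromen-2-yl]methyl}benzoate
Product: 23 3,4,6-trihydroxy-2-[(5-heptyl-7-hydroxy-4-oxo-4H-chromen-2-yl)methyl]benzoic acid
Conditions: H2 (1 atm), 10% Pd/C, EtOAc/MeOH 1:1, rt; filter under Ar
Reagents that add atoms: none
Why: Catalytic hydrogenolysis removes the four benzyl ethers and the benzyl ester under neutral conditions, which avoids decarboxylation of the o,p-dihydroxybenzoic acid, and the chromone C2=C3 bond is not reduced at 1 atm and rt.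

**Compound list**
1 | hexyltriphenylphosphonium bromide | CCCCCC[P+](c1ccccc1)(c1ccccc1)c1ccccc1.[Br-] | starting material
2 | 3,5-dimethoxybenzaldehyde | COc1cc(C=O)cc(OC)c1 | starting material
3 | hexylidenetriphenylphosphorane | CCCCCC=P(c1ccccc1)(c1ccccc1)c1ccccc1 | intermediate
4 | 1-[(Z)-hept-1-en-1-yl]-3,5-dimethoxybenzene (Z drawn; Z/E mixture, geometry removed in step 2) | CCCCC/C=C\c1cc(OC)cc(OC)c1 | intermediate
5 | 1-heptyl-3,5-dimethoxybenzene | CCCCCCCc1cc(OC)cc(OC)c1 | intermediate
6 | 5-heptylbenzene-1,3-diol | CCCCCCCc1cc(O)cc(O)c1 | intermediate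
7 | 1-(2-heptyl-4,6-dihydroxyphenyl)ethan-1-iminium chloride | CCCCCCCc1cc(O)cc(O)c1C(C)=[NH2+].[Cl-] | intermediate
8 | 1-(2-heptyl-4,6-dihydroxyphenyl)ethan-1-one | CCCCCCCc1cc(O)cc(O)c1C(C)=O | intermediate
9 | 1-[4-(benzyloxy)-2-heptyl-6-hydroxyphenyl]ethan-1-one | CCCCCCCc1cc(OCc2ccccc2)cc(O)c1C(C)=O | intermediate
10 | 5-bromo-2,4-dihydroxybenzoic acid | OC(=O)c1cc(Br)c(O)cc1O | starting material
11 | benzyl 2,4-bis(benzyloxy)-5-bromobenzoate | O=C(OCc1ccccc1)c1cc(Br)c(OCc2ccccc2)cc1OCc1ccccc1 | intermediate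
12 | benzyl 2,4-bis(benzyloxy)-5-(4,4,5,5-tetramethyl-1,3,2-dioxaborolan-2-yl)benzoate | CC1(C)OB(OC1(C)C)c1cc(C(=O)OCc2ccccc2)c(OCc2ccccc2)cc1OCc1ccccc1 | intermediate
13 | benzyl 2,4-bis(benzyloxy)-5-hydroxybenzoate | O=C(OCc1ccccc1)c1cc(O)c(OCc2ccccc2)cc1OCc1ccccc1 | intermediate
14 | benzyl 5-(allyloxy)-2,4-bis(benzyloxy)benzoate | C=CCOc1cc(C(=O)OCc2ccccc2)c(OCc2ccccc2)cc1OCc1ccccc1 | intermediate
15 | benzyl 2-allyl-4,6-bis(benzyloxy)-3-hydroxybenzoate | C=CCc1c(O)c(OCc2ccccc2)cc(OCc2ccccc2)c1C(=O)OCc1ccccc1 | intermediate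
16 | benzyl 2-allyl-3,4,6-tris(benzyloxy)benzoate | C=CCc1c(OCc2ccccc2)c(OCc2ccccc2)cc(OCc2ccccc2)c1C(=O)OCc1ccccc1 | intermediate
17 | benzyl 3,4,6-tris(benzyloxy)-2-(2,3-dihydroxypropyl)benzoate (racemic) | OCC(O)Cc1c(OCc2ccccc2)c(OCc2ccccc2)cc(OCc2ccccc2)c1C(=O)OCc1ccccc1 | intermediate
18 | benzyl 3,4,6-tris(benzyloxy)-2-(2-oxoethyl)benzoate | O=CCc1c(OCc2ccccc2)c(OCc2ccccc2)cc(OCc2ccccc2)c1C(=O)OCc1ccccc1 | intermediate
19 | dilithium 5-(benzyloxy)-3-heptyl-2-(1-oxidoethenyl)phenolate | [Li+].[Li+].C=C([O-])c1c(CCCCCCC)cc(OCc2ccccc2)cc1[O-] | intermediate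
20 | benzyl 3,4,6-tris(benzyloxy)-2-{4-[4-(benzyloxy)-2-heptyl-6-hydroxyphenyl]-2-hydroxy-4-oxobutyl}benzoate (racemic) | CCCCCCCc1cc(OCc2ccccc2)cc(O)c1C(=O)CC(O)Cc1c(OCc2ccccc2)c(OCc2ccccc2)cc(OCc2ccccc2)c1C(=O)OCc1ccccc1 | intermediate
21 | benzyl 3,4,6-tris(benzyloxy)-2-{4-[4-(benzyloxy)-2-heptyl-6-hydroxyphenyl]-2,4-dioxobutyl}benzoate | CCCCCCCc1cc(OCc2ccccc2)cc(O)c1C(=O)CC(=O)Cc1c(OCc2ccccc2)c(OCc2ccccc2)cc(OCc2ccccc2)c1C(=O)OCc1ccccc1 | intermediate
22 | benzyl 3,4,6-tris(benzyloxy)-2-{[7-(benzyloxy)-5-heptyl-4-oxo-4H-chromen-2-yl]methyl}benzoate | CCCCCCCc1cc(OCc2ccccc2)cc2oc(Cc3c(OCc4ccccc4)c(OCc4ccccc4)cc(OCc4ccccc4)c3C(=O)OCc3ccccc3)cc(=O)c12 | intermediate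
23 | 3,4,6-trihydroxy-2-[(5-heptyl-7-hydroxy-4-oxo-4H-chromen-2-yl)methyl]benzoic acid | CCCCCCCc1cc(O)cc2oc(Cc3c(O)c(O)cc(O)c3C(=O)O)cc(=O)c12 | target

**Totals and risks**
Total step count: 16. Longest linear sequence: 11 steps (10 → 23, steps 6–16); the other branch is 9 steps (2 → 23, steps 1–5 and 13–16).

The three steps most likely to fail:

Step 13 (aldol addition). The basic dianion may enolise the arylacetaldehyde instead of adding to it, or the lithium aldolate may lactonise onto the ortho benzyl ester. The fallback sets out from 9 and 18 and comes back at 20. Compound 9 is bis-silylated (TMSOTf, Et3N, CH2Cl2, 0 °C) to the aryl silyl ether and silyl enol ether [1-(4-benzyloxy-2-heptyl-6-trimethylsilyloxyphenyl)ethenyloxy]trimethylsilane F1. F1 is then added to 18 in a Lewis-acid Mukaiyama aldol reaction (BF3·OEt2, CH2Cl2, −78 °C), which involves no basic species. Work-up with dilute aqueous HCl hydrolyses both O–Si bonds and gives 20.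

Step 4 (Hoesch acylation). Some acylation between the two hydroxyl groups, or a sluggish reaction with the heptyl homologue, would cost material. The fallback sets out from 5 (step 3 is dropped) and comes back at 8. Friedel–Crafts acetylation of the dimethyl ether (AcCl, AlCl3, CH2Cl2, 0 °C), which goes ortho to the alkyl group and para to a methoxy group, gives 1-(2-heptyl-4,6-dimethoxyphenyl)ethan-1-one F2. BBr3 (4 equiv, CH2Cl2, −78 °C → rt) then cleaves both methyl ethers to give 8.

Step 16 (global hydrogenolysis). The chromone C2=C3 bond may be over-reduced, the flanked benzyl groups may come off incompletely, and the hydroxyquinol product is air-sensitive. The fallback sets out from 22 and comes back at 23. It replaces hydrogen by acidolytic debenzylation with BCl3 and pentamethylbenzene as benzyl-cation scavenger (CH2Cl2, −78 → 0 °C, MeOH quench), which removes all five benzyl groups without a reducing agent. This fallback makes no new compound (F0).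

**Further compounds**
F1 | step 13 | [1-(4-benzyloxy-2-heptyl-6-trimethylsilyloxyphenyl)ethenyloxy]trimethylsilane | C=C(O[Si](C)(C)C)c1c(CCCCCCC)cc(OCc2ccccc2)cc1O[Si](C)(C)C
F2 | step 4 | 1-(2-heptyl-4,6-dimethoxyphenyl)ethan-1-one | CCCCCCCc1cc(OC)cc(OC)c1C(C)=O
F0 | step 16 | none | none
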